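In this flask, at rest, the dormant form holds more of the starting material than the target does: 2.9 parts against 1.37 parts for each part left free.

solid substrate 0.0020 M; second substrate 2.00 mM; gas 0.18 mM (held); time 1.0 h

    starting material + coupling partner ⇌ target (K1 = 7600 L mol⁻¹, k1 = 74 L mol⁻¹ s⁻¹)
    second substrate + coupling partner ⇌ second product (K2 = 2800 L mol⁻¹, k2 = 48 L mol⁻¹ s⁻¹)
    gas ⇌ coupling partner, rate k3*(csat - [coupling partner]) (k3 = 0.37 s⁻¹, csat = 0.18 mM)
    starting material ⇌ dormant form (K4 = 2.9, k4 = 0.068 s⁻¹)
    solid substrate ⇌ starting material, rate k5*(cs5 - [starting material]) while solid is left; crystals form when [starting material] > cs5 (cs5 = 1.4 mM, k5 = 0.23 s⁻¹)

- which holds at 1.0 h: what has brought the reaction to rest, or that it has not come to rest (for what has run out or reacted, a solid counts together with what of it has only dissolved) (it is still moving / all of the solid substrate has reacted / forward and back rates have come level)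
- part of the solid substrate that has turned into other species by 1.0 h (what has only dissolved does not count)
- amount of target at 1.0 h, in percent of the solid substrate charged
- amount of starting material at 1.0 h, in percent of the solid substrate charged
- amount of target if the flask were left three thousand times as long, in percent of the solid substrate charged

- given per volume of solution although it is solid: solid substrate
- at the start none of coupling partner is dissolved
- at the start none of the solid substrate is in solution
- what has only dissolved of solid substrate counts as not reacted
- what has gone from starting material into another species counts as reacted, even if it can come back
- the reaction counts as stopped when no species that holds the solid substrate changes by six tenths of a point or more over the second half of the time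
- starting material means what is dissolved; the solid is not counted in it
- run time (flask): 1.0 h

We work with the fraction left and not with the fraction made. Gas transfer stands still when the coupling partner is at 0.18 mM, so at rest the target's weight w is the equilibrium constant 7600 L mol⁻¹ times 0.18 mM. Each part of free starting material then goes with 2.9 parts of dormant form and w parts of target, which leaves one part in the sum of these: 19.0%. This fraction is the free share f, what stands as starting material of a dissolved charge at rest.

The second way uses rates. Starting material and dormant form relax into each other with a half-life of 0.126 min, so we treat them as one pool, of which 25.6% is free. With the partner held, the pool drains to target by a pseudo-first-order constant 0.00342 s⁻¹, and target returns with 0.00974 s⁻¹. The pool keeps the back constant's part of their sum, 74.0%, and the free part of that is 19.0%, the same number. The rate constant of the step to target cancels, so this agreement checks our bookkeeping and not the constants.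

The second way also gives a time. With the partner held, the pool and target relax with a half-life of 0.878 min, longer than the pool's own and far shorter than 1.0 h. The free share of this charge is 0.380 mM, below the solubility 1.4 mM, so the solid can dissolve completely. We therefore expect this flask to be at rest, with 81.0% converted, 26.0% target and 19.0% starting material, and with the same target after a far longer wait.

The forecast gives forward and back rates have come level, with conversion 81%, target 26%, starting material 19% and a late target of 26%, on the ground that “the flask sits at equilibrium”. The simulated flask gives forward and back rates have come level, conversion 81.0%, target 26.0%, starting material 19.0% and late target 26.0%, as f gave.

The neighbour flask holds 0.0080 M of solid substrate, with everything else as before. There f asks for 1.52 mM of free starting material, more than the solubility 1.4 mM. So we stop the free amount at 1.4 mM, which is 17.5% of that charge. The weights then give 23.9% target, and the part not taken up is 7.81%, which stays solid. The neighbour flask shows 17.5% starting material, 23.9% target and 7.81% solid substrate.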